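**Retrosynthetic overview**
1. Target ⇐ di-O-benzyl 8-hydroxypinoresinol: one hydrogenolysis removes both benzyl groups and cleaves ring B at its benzylic C7'–O bond (reductase-like), leaving ring A.
2. Ring B (C9–O–C7') ⇐ a 4-arylidene oxolane: acid-triggered capture of the C7' benzylic cation by the 9-OH; the obligatory cis ring fusion relays C8 to C8'.
3. Ring A (C9'–O–C7) ⇐ achiral (E,E)-2,3-bis(arylidene)butane-1,4-diol (the bis-styrene tautomer of the 8–8' bis-quinone methide of coniferyl alcohol coupling): desymmetrising asymmetric epoxidation, then opening of the benzylic epoxide by the 9'-OH, sets C8 and C7.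
4. Diene-diol ⇐ double Stobbe condensation of O-benzylvanillin with dimethyl succinate, then ester reduction.
5. Ring order: ring A first, ring B second; ring B is then opened reductively.

Assumption: lignan numbering (C7–C9, C7'–C9') is used in the discussion; the target is the (2R,3S,4S)-oxolane (8-hydroxylariciresinol skeleton), and 4-(benzyloxy)-3-methoxybenzaldehyde is taken as a commercial starting material.

**Step 1**
Reactants: 1 4-(benzyloxy)-3-methoxybenzaldehyde (2.2 equiv); 2 dimethyl succinate
Product: 4 dimethyl (2E,3E)-2,3-bis{[4-(benzyloxy)-3-methoxyphenyl]methylidene}butanedioate, via diacid disodium salt 3 (not isolated)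
Conditions: NaOMe (3 equiv), MeOH, reflux; evaporate; then MeI (3 equiv), DMF, rt
Reagents that add atoms: methyl iodide, CI
Why: Double Stobbe condensation, in which each succinate α-carbon condenses with the aldehyde through a paraconic lactone and E1cB ring opening that places each aryl trans to its carboxylate (E,E), followed by SN2 O-methylation of the crude dicarboxylate; no stereocentre is formed.

**Step 2**
Reactants: 4 dimethyl (2E,3E)-2,3-bis{[4-(benzyloxy)-3-methoxyphenyl]methylidene}butanedioate
Product: 5 (2E,3E)-2,3-bis{[4-(benzyloxy)-3-methoxyphenyl]methylidene}butane-1,4-diol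
Conditions: i-Bu2AlH (5 equiv), CH2Cl2, −78 → 0 °C; aq. potassium sodium tartrate (KNaC4H4O6) work-up
Reagents that add atoms: none
Why: Hydride 1,2-reduction of the two conjugated esters gives the bis-allylic diol without touching the alkenes or benzyl ethers; the product is achiral and its two allylic alcohol units are equivalent, which is what makes the next step a desymmetrisation.

**Step 3**
Reactants: 5 (2E,3E)-2,3-bis{[4-(benzyloxy)-3-methoxyphenyl]methylidene}butane-1,4-diol
Product: 7 (2R,3S,4Z)-2-[4-(benzyloxy)-3-methoxyphenyl]-4-{[4-(benzyloxy)-3-methoxyphenyl]methylidene}-3-(hydroxymethyl)oxolan-3-ol, via epoxy diol 6 (not isolated)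
Conditions: Ti(OiPr)4 (1.0 equiv), L-(+)-diisopropyl tartrate (1.2 equiv), t-BuOOH (1.05 equiv, anhydrous in decane), 4 Å molecular sieves, CH2Cl2, −25 °C, then 0 °C; aq. tartaric acid work-up
Reagents that add atoms: tert-butyl hydroperoxide, CC(C)(C)OO
Why: Proposed new method: a desymmetrising Sharpless asymmetric epoxidation run on the unprotected diol (closest known reaction types: Sharpless epoxidation of (E)-2,3-disubstituted cinnamyl alcohols and Ti(OiPr)4-mediated C3-selective opening of 2,3-epoxy alcohols), in which the L-(+)-tartrate complex delivers oxygen to one face of either equivalent allylic alcohol to give the (2S,3S)-epoxide and so sets C8 (S), after which the titanium-activated, quinone-methide-like p-alkoxybenzylic epoxide carbon is opened with inversion by the remaining 9'-hydroxyl (5-endo epoxide-opening cyclisation forming ring A), setting C7 (R) with the aryl cis to the new tertiary OH; once ring A has closed the remaining alkene is flanked only by a tertiary allylic alcohol, so a second epoxidation is slow.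

**Step 4**
Reactants: 7 (2R,3S,4Z)-2-[4-(benzyloxy)-3-methoxyphenyl]-4-{[4-(benzyloxy)-3-methoxyphenyl]methylidene}-3-(hydroxymethyl)oxolan-3-ol
Product: 8 (1S,2R,5R,6S)-2,6-bis[4-(benzyloxy)-3-methoxyphenyl]-3,7-dioxabicyclo[3.3.0]octan-1-ol (di-O-benzyl 8-hydroxypinoresinol; lignan descriptors 7R,8S,7'S,8'R)
Conditions: TsOH·H2O (10 mol %), CH2Cl2, 0 °C → rt
Reagents that add atoms: none
Why: Acid-catalysed intramolecular Markovnikov hydroalkoxylation, in which protonation of the p-alkoxystyrene at C8' gives the benzylic (O-benzyl quinone methide type) cation at C7' that is captured by the 9-hydroxyl as in the second ring closure of the pinoresinol pathway; only the C8' epimer that leads to the cis-fused bicycle can close (the other cation reverts to the alkene by proton loss), so H-8' ends up cis to the C8 hydroxyl (8'R), while the C7' aryl sits exo (7'S, a centre erased in step 5).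

**Step 5**
Reactants: 8 (1S,2R,5R,6S)-2,6-bis[4-(benzyloxy)-3-methoxyphenyl]-3,7-dioxabicyclo[3.3.0]octan-1-ol
Product: 9 (2R,3S,4S)-2-(4-hydroxy-3-methoxyphenyl)-4-[(4-hydroxy-3-methoxyphenyl)methyl]-3-(hydroxymethyl)oxolan-3-ol (target)
Conditions: H2 (1 atm), 10% Pd/C, MeOH–EtOAc (1:1), rt; stopped after uptake of 3 equiv H2
Reagents that add atoms: none
Why: Catalytic hydrogenolysis removes the two benzyl ethers and cleaves the benzylic C7'–O bond of ring B (mimic of the pinoresinol–lariciresinol reductase step), whereas the C7–O bond of ring A is flanked by the quaternary carbinol C8 (hindered and inductively deactivated) and survives; no stereocentre is touched (C8' changes from R to S only through a change in substituent priorities).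

**Compound list**
1 | 4-(benzyloxy)-3-methoxybenzaldehyde (O-benzylvanillin) | O=Cc1ccc(OCc2ccccc2)c(OC)c1 | starting material
2 | dimethyl succinate | COC(=O)CCC(=O)OC | starting material
3 | disodium (2E,3E)-2,3-bis{[4-(benzyloxy)-3-methoxyphenyl]methylidene}butanedioate | COc1cc(/C=C(/C(=O)[O-])\C(=C/c2ccc(OCc3ccccc3)c(OC)c2)C(=O)[O-])ccc1OCc1ccccc1.[Na+].[Na+] | intermediate (not isolated)
4 | dimethyl (2E,3E)-2,3-bis{[4-(benzyloxy)-3-methoxyphenyl]methylidene}butanedioate | COc1cc(/C=C(/C(=O)OC)\C(=C/c2ccc(OCc3ccccc3)c(OC)c2)C(=O)OC)ccc1OCc1ccccc1 | intermediate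
5 | (2E,3E)-2,3-bis{[4-(benzyloxy)-3-methoxyphenyl]methylidene}butane-1,4-diol | COc1cc(/C=C(/CO)\C(=C/c2ccc(OCc3ccccc3)c(OC)c2)CO)ccc1OCc1ccccc1 | intermediate
6 | (2Z)-3-[4-(benzyloxy)-3-methoxyphenyl]-2-{(2S,3S)-3-[4-(benzyloxy)-3-methoxyphenyl]-2-(hydroxymethyl)oxiran-2-yl}prop-2-en-1-ol | OC[C@@]1(O[C@H]1c1ccc(OCc2ccccc2)c(OC)c1)/C(CO)=C\c1ccc(OCc2ccccc2)c(OC)c1 | intermediate (not isolated)
7 | (2R,3S,4Z)-2-[4-(benzyloxy)-3-methoxyphenyl]-4-{[4-(benzyloxy)-3-methoxyphenyl]methylidene}-3-(hydroxymethyl)oxolan-3-ol | COc1cc(/C=C2/CO[C@H](c3ccc(OCc4ccccc4)c(OC)c3)[C@@]2(O)CO)ccc1OCc1ccccc1 | intermediate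
8 | (1S,2R,5R,6S)-2,6-bis[4-(benzyloxy)-3-methoxyphenyl]-3,7-dioxabicyclo[3.3.0]octan-1-ol | O[C@]12CO[C@H](c3ccc(OCc4ccccc4)c(OC)c3)[C@H]1CO[C@@H]2c1ccc(OCc2ccccc2)c(OC)c1 | intermediate
9 | (2R,3S,4S)-2-(4-hydroxy-3-methoxyphenyl)-4-[(4-hydroxy-3-methoxyphenyl)methyl]-3-(hydroxymethyl)oxolan-3-ol | COc1cc(C[C@H]2CO[C@H](c3ccc(O)c(OC)c3)[C@@]2(O)CO)ccc1O | target

**Step count and risks**
Total steps: 5. Longest linear sequence: 5 (fully linear from 1 and 2). All absolute stereochemistry comes from step 3; the enantiomeric purity should be checked at 7 and can be raised by recrystallising 8.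

Risk 1, step 3. The free 1,4-diol may chelate titanium and lower the rate or the enantioselectivity, and an SN1-like opening could erode the C7 configuration. Fallback: setting out from 5, statistical monosilylation (NaH, t-BuMe2SiCl, THF) gives the mono-silyl ether (2E,3E)-2,3-bis{[4-(benzyloxy)-3-methoxyphenyl]methylidene}-4-[(tert-butyldimethylsilyl)oxy]butan-1-ol F1. A standard catalytic Sharpless epoxidation of its single free allylic alcohol (Ti(OiPr)4 10 mol %, L-(+)-diisopropyl tartrate 12 mol %, t-BuOOH, 4 Å molecular sieves, CH2Cl2, −25 °C) gives the epoxy alcohol [(2S,3S)-3-[4-(benzyloxy)-3-methoxyphenyl]-2-{(1Z)-1-[4-(benzyloxy)-3-methoxyphenyl]-3-[(tert-butyldimethylsilyl)oxy]prop-1-en-2-yl}oxiran-2-yl]methanol F2. Bu4NF in THF followed by pyridinium p-toluenesulfonate frees the 9'-hydroxyl, which opens the benzylic epoxide with inversion, and the sequence comes back to the route at 7.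

Risk 2, step 4. The Brønsted acid may ionise the tertiary allylic alcohol or the cinnamyl-type ring ether, epimerise C7, or let the wrong-face cation undergo Friedel–Crafts closure onto the C7 aryl. Fallback: setting out from 7, Hg(OAc)2 in THF (divalent mercury; reversible mercurinium formation, anti attack of the 9-hydroxyl at benzylic C7', no free cation) gives the bridgehead organomercurial 5-(acetoxymercurio)-2,6-bis[4-(benzyloxy)-3-methoxyphenyl]-3,7-dioxabicyclo[3.3.0]octan-1-ol F3, with mercury on C8' cis to the C8 hydroxyl. NaBH4 in aq. NaOH then replaces mercury by hydrogen with the cis ring fusion retained, and the sequence comes back to the route at 8.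

Risk 3, step 5. Hydrogenolysis may open the wrong benzylic ether (giving the olivil skeleton) or go on to the acyclic triol. Fallback: setting out from 8, ionic hydrogenation (Et3SiH, BF3·OEt2, CH2Cl2, −78 °C) ionises only the C7'–O bond, because a C7 cation is destabilised by the adjacent carbinol, and delivers hydride to give the di-O-benzyl ether of the target, (2R,3S,4S)-2-[4-(benzyloxy)-3-methoxyphenyl]-4-{[4-(benzyloxy)-3-methoxyphenyl]methyl}-3-(hydroxymethyl)oxolan-3-ol F4. A short hydrogenolysis (H2, 10% Pd/C, EtOAc, rt) then removes only the benzyl groups and comes back to the route at 9.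

**Further compounds**
F1 | step 3 | (2E,3E)-2,3-bis{[4-(benzyloxy)-3-methoxyphenyl]methylidene}-4-[(tert-butyldimethylsilyl)oxy]butan-1-ol | COc1cc(/C=C(/CO)\C(=C/c2ccc(OCc3ccccc3)c(OC)c2)CO[Si](C)(C)C(C)(C)C)ccc1OCc1ccccc1
F2 | step 3 | [(2S,3S)-3-[4-(benzyloxy)-3-methoxyphenyl]-2-{(1Z)-1-[4-(benzyloxy)-3-methoxyphenyl]-3-[(tert-butyldimethylsilyl)oxy]prop-1-en-2-yl}oxiran-2-yl]methanol | OC[C@@]1(O[C@H]1c1ccc(OCc2ccccc2)c(OC)c1)/C(CO[Si](C)(C)C(C)(C)C)=C\c1ccc(OCc2ccccc2)c(OC)c1
F3 | step 4 | 5-(acetoxymercurio)-2,6-bis[4-(benzyloxy)-3-methoxyphenyl]-3,7-dioxabicyclo[3.3.0]octan-1-ol (Hg on bridgehead C8', cis to the C8 hydroxyl; other centres as in 8) | O[C@]12CO[C@H](c3ccc(OCc4ccccc4)c(OC)c3)[C@@]1([Hg]OC(C)=O)CO[C@@H]2c1ccc(OCc2ccccc2)c(OC)c1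
F4 | step 5 | (2R,3S,4S)-2-[4-(benzyloxy)-3-methoxyphenyl]-4-{[4-(benzyloxy)-3-methoxyphenyl]methyl}-3-(hydroxymethyl)oxolan-3-ol | COc1cc(C[C@H]2CO[C@H](c3ccc(OCc4ccccc4)c(OC)c3)[C@@]2(O)CO)ccc1OCc1ccccc1
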